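The route disconnects the bond between the lactone carbonyl C1 and arene carbon C7a. C7a lies between C7 (OMe) and C3a, whose substituent C3 carries the lactone oxygen O2, so a carbonate on that oxygen holds its carbonyl within reach of C7a for a five-membered closure. Bromine–lithium exchange at C7a of (S)-1-(2-bromo-3-methoxyphenyl)but-3-enyl methyl carbonate, then 5-exo acyl substitution (Parham cyclization), closes the γ-lactone (ring B) onto the benzene ring (ring A) in one operation, with C3 already set by allylboration. Cross-metathesis/hydrogenation then adds the chiral-pool side chain, and a sterically controlled C–H borylation/oxidation installs the C5 hydroxyl last.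

Key step: step 3

Remark: phthalide numbering is used (C1 carbonyl, O2, C3, C3a, C4–C7, C7a), and the target is treated as the open γ-hydroxy ketone drawn, its ring–chain equilibrium with the cyclic hemiketal not being counted as a separate compound.

Step 1
Reactants: 1 2-bromo-3-methoxybenzaldehyde
Product: 3 (S)-1-(2-bromo-3-methoxyphenyl)but-3-en-1-ol, via borinate ester 2 (not isolated)
Conditions: dIpc2B(allyl) (preformed, salt-free, 1.2 equiv), Et2O, −78 °C; then NaOH, H2O2, 0 °C to rt
Reagents that add atoms: B-allyldiisopinocampheylborane with both isopinocampheyl groups from (+)-α-pinene, C=CCB([C@@H]1C[C@@H]2C[C@H]([C@H]1C)C2(C)C)[C@@H]1C[C@@H]2C[C@H]([C@H]1C)C2(C)C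
Why: Brown allylboration through a closed chair (Zimmerman–Traxler) transition state, in which the (+)-α-pinene-derived isopinocampheyl groups should steer the allyl group to the Si face of the aldehyde and so set C3 as S (aryl ranks above allyl), followed by oxidative cleavage of borinate 2; the aryl bromide is inert to the borane.

Step 2
Reactants: 3 (S)-1-(2-bromo-3-methoxyphenyl)but-3-en-1-ol
Product: 4 (S)-1-(2-bromo-3-methoxyphenyl)but-3-enyl methyl carbonate
Conditions: ClCO2Me, pyridine, DMAP (cat.), CH2Cl2, 0 °C to rt
Reagents that add atoms: methyl chloroformate, COC(=O)Cl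
Why: O-acylation of the secondary alcohol by the chloroformate under nucleophilic catalysis (carbonate formation) leaves the C–O bond of the stereocenter untouched, so the S configuration is kept.

Step 3
Reactants: 4 (S)-1-(2-bromo-3-methoxyphenyl)but-3-enyl methyl carbonate
Product: 7 (S)-7-methoxy-3-(prop-2-enyl)-2-benzofuran-1(3H)-one, via aryllithium 5 (not isolated), via tetrahedral lithium alkoxide 6 (not isolated)
Conditions: t-BuLi (2.1 equiv), THF, −78 °C; then AcOH, −78 °C to rt
Reagents that add atoms: none
Why: Bromine–lithium exchange at the arene carbon that becomes C7a should be much faster at −78 °C than addition of t-BuLi to the carbonate, and aryllithium 5 then attacks the carbonate carbonyl held on O2 to give the cyclic tetrahedral alkoxide 6, which loses methoxide to leave the lactone carbonyl C1 (if 6 opened at the C3 oxygen instead, the alkoxide formed would close again on the methyl ester to the same lactone). The closest known reaction type is the Parham cyclization, the halogen–lithium exchange/intramolecular acyl substitution used for benzo-fused five-membered ketones, lactams and lactones. Ring B closes in the 5-exo-trig mode through the C1–C7a bond. No stereocenter is formed, and C3 stays S because neither its C–O nor its C–H bond takes part. The step needs site selectivity on the arene, fixed by the bromine between the methoxy-bearing carbon and the carbinol-bearing carbon, and chemoselectivity of exchange over carbonyl addition and of acyl transfer over 5-exo carbolithiation of the allyl group, secured by the low temperature, the second equivalent of t-BuLi that destroys tert-butyl bromide and the much faster attack on the carbonyl.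

Step 4
Reactants: 8 8-bromooct-1-ene; 9 (S)-γ-valerolactone
Product: 12 (S)-2-hydroxytridec-12-en-5-one, via oct-7-enylmagnesium bromide 10 (not isolated), via magnesium lactolate 11 (not isolated)
Conditions: Mg, THF, rt; then 9 (1.2 equiv), THF, −78 °C; AcOH, −78 °C
Reagents that add atoms: none
Why: Grignard addition to the γ-lactone at −78 °C should stop at the tetrahedral magnesium lactolate 11, which is protonated before it can collapse to the ketone in the presence of more Grignard reagent, so a single acyl substitution gives the γ-hydroxy ketone and the chiral-pool carbinol center, whose C–O bond is never broken, stays S.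

Step 5
Reactants: 7 (S)-7-methoxy-3-(prop-2-enyl)-2-benzofuran-1(3H)-one; 12 (S)-2-hydroxytridec-12-en-5-one
Product: 14 (3S)-3-[(13S)-13-hydroxy-10-oxotetradecyl]-7-methoxy-2-benzofuran-1(3H)-one, via cross-metathesis alkene 13 (not isolated)
Conditions: second-generation Hoveyda–Grubbs catalyst RuCl2(=CH-C6H4-2-OiPr)(1,3-dimesitylimidazolidin-2-ylidene) (5 mol %), 12 (3 equiv), 1,4-benzoquinone (10 mol %), CH2Cl2, 40 °C; then EtOAc, Pd/C, H2 (1 atm), rt
Reagents that add atoms: none
Why: Olefin cross-metathesis of two unhindered terminal alkenes, driven by loss of ethylene and by the excess of the cheap partner 12, joins the chain, and heterogeneous hydrogenation then saturates the disubstituted alkene 13 (its E/Z ratio is irrelevant) while ketone, lactone and the benzylic C3–O bond of the 3-alkylphthalide are expected to survive 1 atm of H2.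

Step 6
Reactants: 14 (3S)-3-[(13S)-13-hydroxy-10-oxotetradecyl]-7-methoxy-2-benzofuran-1(3H)-one
Product: 16 (3S)-5-hydroxy-3-[(13S)-13-hydroxy-10-oxotetradecyl]-7-methoxy-2-benzofuran-1(3H)-one, via aryl pinacol boronate 15 (not isolated)
Conditions: [Ir(OMe)(cod)]2 (2 mol %), dtbpy (4 mol %), B2pin2 (2.5 equiv), THF, 80 °C; then KHSO5 (Oxone), acetone/H2O, rt
Reagents that add atoms: potassium peroxymonosulfate, [K+].[O-]S(=O)(=O)OO
Why: Iridium-catalysed aromatic C–H borylation is governed by sterics and should choose C5–H, the only ring C–H without an ortho substituent (C4–H adjoins C3a with its branched C3, C6–H adjoins the methoxy group), and oxidation of boronate 15 with KHSO5 replaces boron by hydroxyl at the same carbon (one-pot C–H borylation/oxidation); the excess B2pin2 allows for reversible O-borylation of the side-chain carbinol.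

Compound list
1 | 2-bromo-3-methoxybenzaldehyde | COc1cccc(C=O)c1Br | starting material
2 | (S)-1-(2-bromo-3-methoxyphenyl)but-3-enyl diisopinocampheylborinate | C=CC[C@H](OB([C@@H]1C[C@@H]2C[C@H]([C@H]1C)C2(C)C)[C@@H]1C[C@@H]2C[C@H]([C@H]1C)C2(C)C)c1cccc(OC)c1Br | intermediate (not isolated)
3 | (S)-1-(2-bromo-3-methoxyphenyl)but-3-en-1-ol | C=CC[C@H](O)c1cccc(OC)c1Br | intermediate
4 | (S)-1-(2-bromo-3-methoxyphenyl)but-3-enyl methyl carbonate | C=CC[C@H](OC(=O)OC)c1cccc(OC)c1Br | intermediate
5 | (S)-{2-methoxy-6-[1-(methoxycarbonyloxy)but-3-enyl]phenyl}lithium | C=CC[C@H](OC(=O)OC)c1cccc(OC)c1[Li] | intermediate (not isolated)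
6 | lithium (3S)-1,7-dimethoxy-3-(prop-2-enyl)-1,3-dihydro-2-benzofuran-1-olate (both C1 epimers) | [Li]OC1(OC)O[C@@H](CC=C)c2cccc(OC)c12 | intermediate (not isolated)
7 | (S)-7-methoxy-3-(prop-2-enyl)-2-benzofuran-1(3H)-one | C=CC[C@@H]1OC(=O)c2c(OC)cccc12 | intermediate
8 | 8-bromooct-1-ene | C=CCCCCCCBr | starting material
9 | (S)-γ-valerolactone, (S)-5-methyloxolan-2-one | C[C@H]1CCC(=O)O1 | starting material
10 | oct-7-enylmagnesium bromide | C=CCCCCCC[Mg]Br | intermediate (not isolated)
11 | bromomagnesium (5S)-5-methyl-2-(oct-7-enyl)oxolan-2-olate (both C2 epimers) | C=CCCCCCCC1(O[Mg]Br)CC[C@H](C)O1 | intermediate (not isolated)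
12 | (S)-2-hydroxytridec-12-en-5-one | C=CCCCCCCC(=O)CC[C@H](C)O | intermediate
13 | (3S)-3-[(13S)-13-hydroxy-10-oxotetradec-2-enyl]-7-methoxy-2-benzofuran-1(3H)-one (E/Z mixture) | COc1cccc2c1C(=O)O[C@H]2CC=CCCCCCCC(=O)CC[C@H](C)O | intermediate (not isolated)
14 | (3S)-3-[(13S)-13-hydroxy-10-oxotetradecyl]-7-methoxy-2-benzofuran-1(3H)-one | COc1cccc2c1C(=O)O[C@H]2CCCCCCCCCC(=O)CC[C@H](C)O | intermediate
15 | (3S)-3-[(13S)-13-hydroxy-10-oxotetradecyl]-7-methoxy-5-(4,4,5,5-tetramethyl-1,3,2-dioxaborolan-2-yl)-2-benzofuran-1(3H)-one | COc1cc(B3OC(C)(C)C(C)(C)O3)cc2c1C(=O)O[C@H]2CCCCCCCCCC(=O)CC[C@H](C)O | intermediate (not isolated)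
16 | (3S)-5-hydroxy-3-[(13S)-13-hydroxy-10-oxotetradecyl]-7-methoxy-2-benzofuran-1(3H)-one | COc1cc(O)cc2c1C(=O)O[C@H]2CCCCCCCCCC(=O)CC[C@H](C)O | target

Total step count: 6. Longest linear sequence: 5 steps (steps 1, 2, 3, 5 and 6).

Steps most likely to fail

Step 3. The risk is attack of t-BuLi on the carbonate carbonyl, or protonation of the aryllithium before acyl transfer, so that debrominated or tert-butyl ketone material forms in place of the lactone. Fallback: from alcohol 3, NaH and Et2NCOCl in THF would give (S)-1-(2-bromo-3-methoxyphenyl)but-3-enyl N,N-diethylcarbamate F1, whose carbonyl resists alkyllithium attack. t-BuLi in THF at −78 °C would then bring about bromine–lithium exchange and 1,4 O-to-C carbamoyl transfer to (S)-N,N-diethyl-2-(1-hydroxybut-3-enyl)-6-methoxybenzamide F2. TsOH in hot toluene would lactonize F2 with loss of diethylamine, and the route is rejoined at 7.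

Step 6. The risk is reduction of the chain ketone by the pinacolborane formed during borylation, or consumption of the boron reagent by the free carbinol, so that the arene is not borylated cleanly. Fallback: from 14, MeOH, CH(OMe)3 and PPTS would close the γ-hydroxy ketone to the cyclic methyl ketal (3S)-7-methoxy-3-{9-[(5S)-2-methoxy-5-methyloxolan-2-yl]nonyl}-2-benzofuran-1(3H)-one F3, which hides both ketone and hydroxyl. The borylation of step 6 followed by oxidation with buffered NaBO3·4H2O would give (3S)-5-hydroxy-7-methoxy-3-{9-[(5S)-2-methoxy-5-methyloxolan-2-yl]nonyl}-2-benzofuran-1(3H)-one F4. PPTS in wet acetone would then hydrolyse the ketal with loss of methanol, and the route is rejoined at 16.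

Step 4. The risk is early collapse of the magnesium lactolate and a second addition of the Grignard reagent, leading to a tertiary alcohol. Fallback: from lactone 9, MeNHOMe·HCl and AlMe3 in CH2Cl2 would open the ring to (S)-4-hydroxy-N-methoxy-N-methylpentanamide F5. F5 would be treated at once with Grignard reagent 10 (2.5 equiv, the first of which deprotonates the hydroxyl) in THF at 0 °C; the chelated tetrahedral adduct cannot add a second time, and work-up, with loss of N,O-dimethylhydroxylamine, rejoins the route at 12.

Further compounds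
F1 | step 3 | (S)-1-(2-bromo-3-methoxyphenyl)but-3-enyl N,N-diethylcarbamate | C=CC[C@H](OC(=O)N(CC)CC)c1cccc(OC)c1Br
F2 | step 3 | (S)-N,N-diethyl-2-(1-hydroxybut-3-enyl)-6-methoxybenzamide | C=CC[C@H](O)c1cccc(OC)c1C(=O)N(CC)CC
F3 | step 6 | (3S)-7-methoxy-3-{9-[(5S)-2-methoxy-5-methyloxolan-2-yl]nonyl}-2-benzofuran-1(3H)-one | COc1cccc2c1C(=O)O[C@H]2CCCCCCCCCC1(OC)CC[C@H](C)O1
F4 | step 6 | (3S)-5-hydroxy-7-methoxy-3-{9-[(5S)-2-methoxy-5-methyloxolan-2-yl]nonyl}-2-benzofuran-1(3H)-one | COc1cc(O)cc2c1C(=O)O[C@H]2CCCCCCCCCC1(OC)CC[C@H](C)O1
F5 | step 4 | (S)-4-hydroxy-N-methoxy-N-methylpentanamide | C[C@H](O)CCC(=O)N(C)OC
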